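The runs were computed for substances that don't exist.

| setting | eta | beta | delta |
|---|---|---|---|
| starting material | 50.0 mM | 150 mM | 150 mM |
| partner | 40.0 mM | 40.0 mM | 40.0 mM |
| catalyst | 5.00 mM | 5.00 mM | 10.0 mM |
| time |  |  | 25 min |

| eta run: time / min | eta run: [target] / mM | beta run: time / min | beta run: [target] / mM |
|---|---|---|---|
| 1.0 | 1.40 | 1.0 | 1.39 |
| 1.7 | 3.02 | 1.7 | 2.91 |
| 2.9 | 6.38 | 2.9 | 7.38 |
| 5.0 | 12.03 | 5.0 | 14.18 |
| 8.5 | 19.23 | 8.5 | 22.25 |
| 15 | 26.28 | 15 | 29.74 |
| 25 | 29.28 | 25 | 31.93 |

(scatter of a reading: 0.2 mM)

1. how the opening rate goes with [starting material] round the charge of the eta run: the exponent of the rate at two percent of starting material gone to target (one fixed amount of target, the same in the runs compared)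
2. target in the delta run at 25 min, as a share of the starting material charged

- Overall: starting material + partner -> target, with catalyst as catalyst.
- Constant volume, constant temperature.
- The analysis sees a species whether free or bound.
- An order is taken over about fifteen percent of the charge, up and down.

Of the constants a fit could hand me I want one, so I ask first what the delta answer leans on. Partner is the limiting reagent in the delta run, 40.0 mM against 150 mM of starting material. In the beta run c(target) reaches 31.93 mM, below the partner charge, and it has nearly stopped rising. I assume that partner leaves by two first-order paths, and I take that last reading as the stall. The gap to it closes at 0.229 min⁻¹ between 8.5 min and 15 min. Multiplying by the share of partner missing from target gives 0.0461 min⁻¹, the loss constant, the first-order rate constant at which partner goes anywhere but to target. The remainder, 0.183 min⁻¹, is the path to target in the beta run.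

The delta run differs from the beta run in its catalyst, and if that path follows the catalyst in proportion it becomes 0.365 min⁻¹. Now the inputs, in turn. Time barely counts: 25 min holds 10.3 lifetimes of partner. An order of 0.5 in catalyst instead of one moves the answer by 1.1 percentage points. A doubled loss constant moves it by 2.4 points, so that constant needs reading more carefully. My number is 35.5 mM of target, or 23.7 % of the starting material charged.

The forecast gives 0.1 (−0.1 to 0.35) for the order and 25 % (21.5 % to 26.7 %) for the delta run, higher than mine. Of the stall it says: “I suspect catalyst death (or partner loss)”.

The flask gives 0.12 for the order and 23.4 % for the delta run, which is 35.1 mM of target.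

    active catalyst + starting material ⇌ catalyst-substrate complex, settled at all times (37.90 M⁻¹)
    catalyst-substrate complex + partner ⇌ ternary complex, settled at all times (45.80 M⁻¹)
    ternary complex → target + active catalyst (1.446 min⁻¹)
    catalyst + partner → active catalyst + partner (21.90 M⁻¹ min⁻¹)
    partner → lost reagent (0.03336 min⁻¹)

A fit in which the catalyst dies by itself keeps a root mean square residual of 7.9 in units of the scatter. In the eta run the gap closes at 0.186 min⁻¹, so the loss constant I read from the beta run, 0.0461 min⁻¹, puts the eta stall at 30.1 mM, and the last eta reading is 29.28 mM.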